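E and J are charged at 0.14 M and 0.140 M. With one J per G, G stands under the cap, the smaller charge (the limiting reagent's), and here the two charges are equal: 0.140 M.

- cedar: E 0.14 M; J 0.14 M; the very flask that is asked about, followed so far
- flask: E 0.14 M; J 0.140 M; time 8.0 d; volume of the second phase over the first 0.50

- cedar (time / h: G / %, E / %): 2.50: 6.8, 90.9; 6.00: 12.0, 77.2; 15.0: 11.8, 55.3; 40.0: 7.5, 33.3

(scatter of a reading: 0.5 percentage points)

- in the second phase: J; everything else is in the first
- charges count per volume of the first phase; a concentration in a rate is the amount of a species over the volume of its own phase; every rate counts per litre of the first phase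
- the earlier runs hold the two phases in the same ratio of volumes as the flask asked about

- when, up to 8.0 d, the flask holds most G
- the amount of G, in percent of the E charged, at that time

Two extreme flasks can be solved in the head. If G were kept, G would equal the E spent, 66.7 % at 40.0 h, climbing towards the cap. If G were lost as fast as it formed, G would stay near zero. So the retained share, G over E spent, would be full in the first extreme flask and near nil in the second. The cedar run lies between:

0.526 at 6.00 h, 0.264 at 15.0 h

G reads 12.0 % and 11.8 % at those times, apart by less than the scatter 0.5 percentage points, so the peak is put midway, with the mean share and the mean E spent: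

time 0.438 d

G 13.3 %

The forecast gave 0.42 d (0.31 d to 0.54 d) and 13.5 % (12.5 % to 14.8 %), saying: “The peak therefore lies between those two points”.

The flask peaks at 0.400 d with 12.6 %.

    E + Q → G (k = 0.440 L mol⁻¹ h⁻¹)
    Q ⇌ J, rate k2*([Q] - [J]/K2) per volume of the first phase (partition coefficient = 0.400, kL = 0.270 h⁻¹)
    Q + G → L (k = 0.550 L mol⁻¹ h⁻¹)
    E + G → D (k = 0.480 L mol⁻¹ h⁻¹)
    Q + G → Z (k = 1.10 L mol⁻¹ h⁻¹)

That peak is 0.0176 M of G against the cap of 0.140 M, and it stands below the reckoned height by 0.70 points. The neighbour flask takes 0.35 M of E with J unchanged. J is then the limiting reagent, and the same cap is 40.0 % of that E charge. G in the neighbour flask peaks at 8.23 %, below the cap. Its E left at 8.00 d is 47 %, so the E spent, 53.0 %, exceeds the cap.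

All runs come from a simulation with made-up constants, noise included.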